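Z + G ⇌ ZG acting on its own, from a charge without ZG, cannot lower [ZG], yet in the south run it goes from 23.8% to 17.3% of the Z charged while [Z] climbs from 59.1% to 65.9%. That was the opening remark of a short meeting on these flasks:

| flask | Z | G | X | temperature | remark | time |
|---|---|---|---|---|---|---|
| south | 0.80 M | 0.96 M | 0.80 M | 20 °C | run made earlier |  |
| west | 0.80 M | 0.96 M | 0.80 M | 62 °C | run made earlier |  |
| ochre | 1.6 M | 0.960 M | 0.800 M | 50 °C |  | 12 min |
| green | 1.6 M | 0.960 M | 0.800 M | 25 °C |  | 12 min |
| grey | 1.6 M | 0.960 M | 0.800 M | 100 °C |  | 12 min |
| violet | 1.6 M | 0.960 M | 0.800 M | 75 °C |  | 12 min |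

| run | time / min | ZG / % | ZX / % | Z / % |
|---|---|---|---|---|
| south | 6.00 | 23.8 | 16.3 | 59.1 |
| south | 12.0 | 20.6 | 15.3 | 61.0 |
| south | 20.0 | 21.9 | 17.1 | 63.1 |
| south | 25.0 | 18.2 | 17.7 | 62.3 |
| south | 40.0 | 17.3 | 16.0 | 65.9 |
| west | 0.833 | 6.1 | 22.4 | 72.7 |
| west | 1.50 | 3.7 | 21.8 | 74.4 |
| west | 3.00 | 0 | 20.5 | 79.6 |
| west | 4.00 | 0 | 20.8 | 78.7 |
| west | 6.00 | 0 | 22.0 | 78.2 |

(readings scatter by 1 percentage point)

* the flask with the highest share of ZG in all that became ZG or ZX ("all alike" if they lie within 1.5 percentage points) (ochre / green / grey / violet / all alike)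
* share of ZG in all that became ZG or ZX, ochre
* share of ZG in all that became ZG or ZX, green
* share of ZG in all that became ZG or ZX, grey
* share of ZG in all that became ZG or ZX, violet

- the numbers in the tables scatter with a standard deviation of 1 percentage point

The first speaker pointed at [ZX] on the board. It stays within the scatter, from 16.3% to 16.0% in south and from 22.4% to 22.0% in west. She argued that the ZX side of the asked share therefore stands still in these runs, so the question becomes how much ZG outlasts the clock.

The second speaker proposed one number per temperature. He read a fade rate of 0.00938 /min from the first and last south readings. From west he took 0.750 /min from the first two readings, since its later ones stand at 0%. Drawing the logarithm of the rate straight against temperature, he obtained 63.3 min for green as the inverse of the rate. He called this the fade time, the minutes in which [ZG] shrinks by a factor e, a pseudo-first-order lifetime.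

The third speaker reckoned the others the same way: ochre 4.66 min, violet 0.344 min, grey 0.0253 min. She held these against the asked 12 min. Green's fade time is the longest and exceeds the clock, so she reckoned that green keeps 82.7% of its ZG. By the same reckoning ochre keeps 7.61%, and violet and grey, with fade times far shorter than the clock, keep none worth counting. The meeting committed to green.

The forecast said green, with 52% (45% to 58%) for green, 4% (1% to 12%) for ochre, and 0% for violet and 0% for grey, on the ground that “ZG then fades while Z returns, so G is being slowly destroyed”.

The flasks give green as the highest, with green 53.6%, ochre 7.79%, violet 0% and grey 0%.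

    Z + G ⇌ ZG (K = 2.40 /M, k = 0.120 /M/s, Ea = 59.0 kJ/mol, ΔH = −19.0 kJ/mol)
    X + G → XG (k = 0.570 /M/s, Ea = 47.0 kJ/mol)
    Z + X → ZX (k = 0.0900 /M/s, Ea = 52.0 kJ/mol)
    G → D (k = 0.0150 /s, Ea = 83.0 kJ/mol)
    (constants at 50 °C)

In ochre, ZG stands at 5.07% after 6.00 min and 1.46% after 12.0 min, a fade time of 4.82 min against the reckoned 4.66 min. Now take grey with 0.64 M of Z. Its temperature is grey's, so the reckoned fade time remains 0.0253 min, far shorter than 12 min, and the reckoning expects no ZG at the asked time. That neighbouring flask shows a share of 0%, with 0% of its G unbound and ZX at 32.8% of its Z.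

(The readings stem from a simulated flask with constants of no real substance, and the scatter is random.)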